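Side product cannot be read from one reading, since it grows while first end groups and links stand together and neither stands still.

| flask | first end groups | second end groups | remark | time |
|---|---|---|---|---|
| north-east | 10 mM | 0.90 equiv | run made earlier |  |
| north | 6.7 mM | 0.90 equiv | run made earlier |  |
| east | 15 mM | 0.90 equiv | run made earlier |  |
| winter | 10 mM | 0.900 equiv (fed, over 2.5 h) | all else is in the flask from the start; the feed brings no volume worth counting | 3.0 h |
| noon | 10 mM | 0.900 equiv | everything together at the start | 3.0 h |
| dawn | 10 mM (fed, over 2.5 h) | 0.900 equiv | all else is in the flask from the start; the feed brings no volume worth counting | 3.0 h |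
| midnight | 10 mM | 0.900 equiv (fed, over 15 min) | all else is in the flask from the start; the feed brings no volume worth counting | 3.0 h |
| spring | 10 mM (in portions, 2, over 2.5 h) | 0.900 equiv | first portion at the start, last at 2.5 h | 3.0 h |

| run | time / h | links / % | side product / % |
|---|---|---|---|
| north-east | 0.250 | 53.9 | 0.6 |
| north-east | 0.333 | 60.2 | 2.0 |
| north-east | 0.500 | 65.8 | 1.6 |
| north-east | 0.833 | 72.8 | 1.9 |
| north-east | 1.33 | 78.2 | 4.7 |
| north-east | 2.00 | 80.1 | 6.5 |
| north-east | 3.00 | 81.3 | 9.3 |
| north | 0.417 | 57.6 | 1.0 |
| north | 0.833 | 70.1 | 2.8 |
| north | 1.33 | 74.4 | 4.4 |
| north | 1.50 | 75.6 | 4.4 |
| north | 2.00 | 78.3 | 4.5 |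
| north | 2.50 | 79.7 | 5.6 |
| north | 3.00 | 80.9 | 6.8 |
| east | 0.250 | 60.1 | 1.6 |
| east | 0.333 | 65.1 | 1.3 |
| east | 0.500 | 70.3 | 2.9 |
| east | 0.833 | 75.2 | 5.0 |
| east | 1.33 | 77.9 | 6.8 |
| east | 2.00 | 79.2 | 9.7 |
| east | 3.00 | 80.6 | 11.8 |

(each reading ± 0.5 percentage points)

- in percentages every species weighs as the first end groups in it: one side product counts as two
- for links the idle adduct is counted in
- the analysis behind the earlier runs scatters by 0.5 percentage points, standard deviation
- candidate steps: first end groups + links -> side product; second end groups + links <-> idle adduct; first end groups + second end groups -> links + released group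

- the best flask by share of links in links plus side product; "all alike" if 1.5 percentage points covers them all (winter / noon / dawn / midnight / spring / all alike)
- share of links in links plus side product at the end, winter
- share of links in links plus side product at the end, noon
- share of links in links plus side product at the end, dawn
- share of links in links plus side product at the end, midnight
- share of links in links plus side product at the end, spring

So I used two times. Let a and l be first end groups and links as fractions of the charge. The overlap time T is the integral of a·l over the run. The side time t_s is what turns overlap into side product: the percentage O equals T over t_s. In the north-east run I took a as what links and side product leave, and between 0.500 h and 3.00 h found T = 0.320 h. Side product rose 7.7 percentage points meanwhile, so t_s = 4.16 h at 10 mM. The step has two partners, so I took t_s as inverse to the charge.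

For winter I supposed, as a crude step that no earlier run tested, that links follow the feed of second end groups, the limiting reagent. That gave T = 0.495 h and a first O of 11.9%. But side product eats a and l, shrinking T by O times a quarter of the run. Going round until it stopped put 0.750 h beside t_s and gave O = 10.1%.

The forecast said spring, with winter 87.2%, noon 90%, dawn 93.3%, midnight 90% and spring 95.5%, holding that “selectivity depends on keeping first end groups and links from coexisting”.

The flasks gave spring as best, with winter 87.1%, noon 90.0%, dawn 94.3%, midnight 90.1% and spring 96.2%.

    first end groups + links → side product (k = 12.0 L mol⁻¹ h⁻¹)
    second end groups + links ⇌ idle adduct, settled at all times (K = 120 L mol⁻¹)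
    first end groups + second end groups → links + released group (k = 750 L mol⁻¹ h⁻¹)

Winter held 10.6% side product at 3.00 h, against my 10.1%, though its links stood at 41.2% at 1.50 h, when second end groups equal to 54.0% of the first end groups charged had been fed, so links had not followed the feed. For the neighbour of winter charged with 40 mM I kept the crude step, whose T holds no charge, so T stayed in the reckoning, while t_s shortens to 1.04 h, below winter's. The same reckoning gives O = 27.7%. That neighbour held 30.2% side product and 6.28% first end groups, against winter's 10.6% and 17.5%, and its share of links was 67.8%.

The runs were computed on assumed constants; noise was put on by code.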